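**Plan**
1. Ring locants: C1 = CH–indolyl, C2 = CH=, C3 = C(CH3)=, C4, C5 = CH2, C6 = quaternary C. Retrosynthetic cuts, in order: the ring alkene C2=C3 (to a 1,6-keto aldehyde); the C1–C6 bond (retro-Ireland–Claisen to an arylacetate of a (Z)-allylic, benzylic alcohol); the alkene C–CH2 bond of that alcohol (B-alkyl Suzuki) and its carbinol–alkyne bond (aldehyde + propyne); both indole halves go back to one bromide made from 5-bromoindole and isoprene.
2. Enabling feature: the ring's only double bond is isolated and trisubstituted, so both of its carbons can be carbonyl carbons of like (acceptor) polarity, an aldehyde at C2 and a methyl ketone at C3, six atoms apart along C2–C1–C6–C5–C4–C3. At that oxidation level C2–C1–C6–CH=CH–indolyl is a γ,δ-unsaturated carbonyl, the Claisen retron that carries the E-styrene and both stereocentres.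
3. Forward: one indole bromide gives the aldehyde (styrene half) and the arylacetic acid (benzylic half); aldehyde → (S)-propargylic alcohol → (Z)-iodoalkene → (Z)-allylic alcohol with a masked 3-oxobutyl arm; esterification; Ireland–Claisen joins the chain at C1–C6; reduction, unmasking and oxidation give the keto aldehyde; the six-membered ring, the only carbocycle made in the route, is closed by reductive carbonyl coupling; N-desilylation ends the route.
4. Stereochemistry: the carbinol is set by a BINOL–titanium alkynylation (reagent control). A chair Claisen transition state ((Z)-silyl ketene acetal, (Z)-alkene, carbinol aryl equatorial) transfers it to C1 (R), C6 (S) and the E-alkene. The ring closure creates no stereocentre.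

Key step: step 13

Remark: Ar stands for 3-(2-methylbut-3-en-2-yl)-1-(triisopropylsilyl)-1H-indol-5-yl; the target is the (1R,6S) enantiomer, as written in the SMILES of compound 27; compounds 1, 2, 7, 12 and 15 are assumed to be commercial.

**Step 1**
Reactants: 1 5-bromo-1H-indole; 2 isoprene (2-methylbuta-1,3-diene)
Product: 3 5-bromo-3-(2-methylbut-3-en-2-yl)-1H-indole
Conditions: [Rh(cod)Cl]2 (cat.), DTBM-SEGPHOS (cat.), camphorsulfonic acid (cat.), 2 (excess), 1,2-dichloroethane, 60 °C, sealed tube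
Reagents that add atoms: none
Why: A rhodium hydride adds to isoprene to give a 1,1-dimethyl-π-allyl complex that indole C3 attacks at the more substituted terminus (branch-selective hydroarylation of a 1,3-diene, a reaction type known for C3–H indoles with isoprene); C–Br and N–H should be spectators.

**Step 2**
Reactants: 3 5-bromo-3-(2-methylbut-3-en-2-yl)-1H-indole
Product: 4 5-bromo-3-(2-methylbut-3-en-2-yl)-1-(triisopropylsilyl)-1H-indole (Ar–Br)
Conditions: NaH, THF, 0 °C; i-Pr3SiCl, 0 °C → rt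
Reagents that add atoms: triisopropylsilyl chloride, CC(C)[Si](Cl)(C(C)C)C(C)C
Why: N-silylation of the sodium indolide; the bulky silyl group blocks N–H and C2 metalation in the later organometallic steps and is fluoride-labile at the end.

**Step 3**
Reactants: 4 Ar–Br
Product: 6 3-(2-methylbut-3-en-2-yl)-1-(triisopropylsilyl)-1H-indole-5-carbaldehyde (Ar–CHO), via aryllithium 5 (not isolated)
Conditions: t-BuLi (2.1 equiv), THF, –78 °C; DMF, –78 → 0 °C; H2O
Reagents that add atoms: N,N-dimethylformamide, CN(C)C=O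
Why: Bromine–lithium exchange and formylation of the aryllithium with DMF (Bouveault-type); the hindered N-silyl group and the neopentyl vinyl group should be inert to t-BuLi at –78 °C.

**Step 4**
Reactants: 6 Ar–CHO; 7 propyne
Product: 9 (1S)-1-Ar-but-2-yn-1-ol, via ethyl(prop-1-ynyl)zinc 8 (not isolated)
Conditions: 7 (excess), Et2Zn, Cy2NH (cat.), Et2O, rt; then (R)-BINOL (cat.), Ti(OiPr)4 (1 equiv), 6, rt
Reagents that add atoms: none
Why: BINOL–Ti(OiPr)4-catalysed enantioselective addition of an alkynylzinc to an aryl aldehyde; the (R)-BINOL complex is expected, by analogy with its other organozinc additions, to deliver the alkynyl group to the Re face and set the (S)-carbinol (alkynyl ranks above aryl).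

**Step 5**
Reactants: 9 (1S)-1-Ar-but-2-yn-1-ol
Product: 11 (1R,2Z)-3-iodo-1-Ar-but-2-en-1-ol, via sodium alkenylaluminate 10 (not isolated)
Conditions: NaAlH2(OCH2CH2OCH3)2, THF, 0 °C → rt; then I2, THF, –78 → 0 °C
Reagents that add atoms: iodine, II
Why: Alkoxide-directed trans-hydroalumination of the propargylic alcohol puts aluminium on the distal alkyne carbon cis to the carbinol carbon, and iodinolysis with retention gives the (Z)-3-iodoallylic alcohol; the stereocentre is untouched and is called R only because aryl now outranks alkenyl.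

**Step 6**
Reactants: 11 (1R,2Z)-3-iodo-1-Ar-but-2-en-1-ol; 12 2-methyl-2-vinyl-1,3-dioxolane
Product: 14 (1R,2Z)-3-methyl-5-(2-methyl-1,3-dioxolan-2-yl)-1-Ar-pent-2-en-1-ol, via B-alkyl-9-BBN adduct 13 (not isolated)
Conditions: 12 (1.6 equiv), 9-BBN-H (1.5 equiv), THF, 0 °C → rt; then 11, PdCl2(dppf) (cat.), AsPh3 (cat.), Cs2CO3, DMF–H2O, rt
Reagents that add atoms: none
Why: B-alkyl Suzuki–Miyaura coupling (anti-Markovnikov hydroboration, then sp3–sp2 coupling with retention of alkene geometry) places the masked 3-oxobutyl chain cis to the carbinol carbon; 12 is kept in excess over 9-BBN-H so that no B–H reaches the neopentyl vinyl group.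

**Step 7**
Reactants: 4 Ar–Br; 15 ethyl bromoacetate
Product: 17 ethyl 2-Ar-acetate, via Reformatsky reagent 16 (not isolated)
Conditions: 15, Zn dust (Me3SiCl-activated), THF, rt; then 4, Pd(dba)2 (cat.), XPhos (cat.), THF, rt
Reagents that add atoms: none
Why: Negishi-type palladium-catalysed α-arylation of an ester with a Reformatsky reagent, which should tolerate the N-silyl group and the neopentyl alkene at room temperature.

**Step 8**
Reactants: 17 ethyl 2-Ar-acetate
Product: 18 2-Ar-acetic acid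
Conditions: LiOH, THF–MeOH–H2O, rt; then 1 M HCl to pH 4, 0 °C
Reagents that add atoms: lithium hydroxide, [Li+].[OH-]
Why: Saponification of an unhindered ethyl ester; the N-triisopropylsilyl group is expected to survive dilute hydroxide at room temperature and brief mild acidification.

**Step 9**
Reactants: 14 (1R,2Z)-3-methyl-5-(2-methyl-1,3-dioxolan-2-yl)-1-Ar-pent-2-en-1-ol; 18 2-Ar-acetic acid
Product: 19 (1R,2Z)-3-methyl-5-(2-methyl-1,3-dioxolan-2-yl)-1-Ar-pent-2-en-1-yl 2-Ar-acetate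
Conditions: DCC, DMAP (cat.), CH2Cl2, 0 °C → rt; Et3N-deactivated silica
Reagents that add atoms: none
Why: Steglich esterification under neutral conditions should avoid ionisation of the benzylic, allylic alcohol and leave its configuration untouched.

**Step 10**
Reactants: 19 (1R,2Z)-3-methyl-5-(2-methyl-1,3-dioxolan-2-yl)-1-Ar-pent-2-en-1-yl 2-Ar-acetate
Product: 22 (2R,3S,4E)-3-methyl-3-[2-(2-methyl-1,3-dioxolan-2-yl)ethyl]-2,5-di-Ar-pent-4-enoic acid, via (Z)-silyl ketene acetal 20 (not isolated), via trimethylsilyl ester 21 (not isolated)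
Conditions: KN(SiMe3)2, THF–DMPU, –78 °C; Me3SiCl, –78 °C → rt, then 50 °C if needed; aq. NH4Cl
Reagents that add atoms: none
Why: Ireland–Claisen rearrangement: the arylacetate should give the (Z)-silyl ketene acetal (aryl cis to OSiMe3), and a chair transition state with the carbinol aryl equatorial and the (Z)-alkene arm axial forms the benzylic–quaternary C–C bond, transferring the carbinol configuration to C2 (R) and C3 (S) and giving the E-styrene; the silyl ester hydrolyses on work-up.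

**Step 11**
Reactants: 22 (2R,3S,4E)-3-methyl-3-[2-(2-methyl-1,3-dioxolan-2-yl)ethyl]-2,5-di-Ar-pent-4-enoic acid
Product: 24 (5S,6R)-7-hydroxy-5-methyl-6-Ar-5-[(E)-2-Ar-ethenyl]heptan-2-one, via hydroxy ketal 23 (not isolated)
Conditions: LiAlH4, THF, 0 → 40 °C; aq. potassium sodium tartrate (KNaC4H4O6) work-up; then PPTS (cat.), acetone–H2O, 45 °C
Reagents that add atoms: water, O
Why: LiAlH4 reduces the carboxylic acid to the primary alcohol without touching alkenes, ketal or N–Si bonds, and mild acid-catalysed ketal hydrolysis then unmasks the methyl ketone before the epimerisable aldehyde exists.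

**Step 12**
Reactants: 24 (5S,6R)-7-hydroxy-5-methyl-6-Ar-5-[(E)-2-Ar-ethenyl]heptan-2-one
Product: 25 (2R,3S)-3-methyl-6-oxo-2-Ar-3-[(E)-2-Ar-ethenyl]heptanal
Conditions: Dess–Martin periodinane, pyridine, CH2Cl2, 0 °C → rt; used at once
Reagents that add atoms: none
Why: Dess–Martin oxidation of the primary alcohol under pyridine buffering should give the α-aryl aldehyde without epimerisation or over-oxidation.

**Step 13**
Reactants: 25 (2R,3S)-3-methyl-6-oxo-2-Ar-3-[(E)-2-Ar-ethenyl]heptanal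
Product: 26 (1R,6S)-3,6-dimethyl-1-Ar-6-[(E)-2-Ar-ethenyl]cyclohex-2-ene
Conditions: TiCl3(DME)1.5, Zn–Cu couple, DME, reflux; 25 added by syringe pump at high dilution
Reagents that add atoms: none
Why: Low-valent titanium transfers single electrons to the aldehyde (chain C1) and the methyl ketone (chain C6), two acceptor carbons of like polarity; the ketyl species couple to a cyclic titanium pinacolate, which is deoxygenated on the titanium surface to the C=C bond. The closest known reaction type is the intramolecular McMurry coupling of 1,6-keto aldehydes to 1-methylcyclohexenes. The six-membered carbocycle closes by carbonyl–carbonyl reductive coupling across chain C1–C6 (formally a 6-exo attack of one ketyl on the other carbonyl), so the double bond can only lie between the two former carbonyl carbons and its trisubstituted position is unambiguous. No stereocentre is created: chain C2 (R) and C3 (S) become ring C1 and C6, and the only stereochemical demand is that the α-aryl aldehyde centre is not enolised, which slow addition of 25 to an excess of pre-formed reagent is meant to secure by keeping the free aldehyde concentration low. Chemoselectivity rests on the oxophilicity of titanium, which should leave the styrene, the two neopentyl vinyl groups and the N–Si bonds alone, while high dilution and the favourable ring size suppress intermolecular coupling.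

**Step 14**
Reactants: 26 (1R,6S)-3,6-dimethyl-1-Ar-6-[(E)-2-Ar-ethenyl]cyclohex-2-ene
Product: 27 5-[(1R,6S)-3,6-dimethyl-6-{(E)-2-[3-(2-methylbut-3-en-2-yl)-1H-indol-5-yl]ethenyl}cyclohex-2-en-1-yl]-3-(2-methylbut-3-en-2-yl)-1H-indole
Conditions: Bu4NF, THF, 0 °C → rt
Reagents that add atoms: none
Why: Fluoride-induced N-desilylation of both indoles under conditions that should leave the 1,5-diene, the styrene and the tertiary allyl groups untouched.

**Compound list**
1 | 5-bromo-1H-indole | Brc1ccc2[nH]ccc2c1 | starting material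
2 | isoprene (2-methylbuta-1,3-diene) | C=CC(C)=C | starting material
3 | 5-bromo-3-(2-methylbut-3-en-2-yl)-1H-indole | Brc1ccc2[nH]cc(C(C)(C)C=C)c2c1 | intermediate
4 | 5-bromo-3-(2-methylbut-3-en-2-yl)-1-(triisopropylsilyl)-1H-indole (Ar–Br) | Brc1ccc2n([Si](C(C)C)(C(C)C)C(C)C)cc(C(C)(C)C=C)c2c1 | intermediate
5 | [3-(2-methylbut-3-en-2-yl)-1-(triisopropylsilyl)-1H-indol-5-yl]lithium | [Li]c1ccc2n([Si](C(C)C)(C(C)C)C(C)C)cc(C(C)(C)C=C)c2c1 | intermediate
6 | 3-(2-methylbut-3-en-2-yl)-1-(triisopropylsilyl)-1H-indole-5-carbaldehyde (Ar–CHO) | O=Cc1ccc2n([Si](C(C)C)(C(C)C)C(C)C)cc(C(C)(C)C=C)c2c1 | intermediate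
7 | propyne | CC#C | starting material
8 | ethyl(prop-1-ynyl)zinc | CC[Zn]C#CC | intermediate
9 | (1S)-1-Ar-but-2-yn-1-ol | CC#C[C@@H](O)c1ccc2n([Si](C(C)C)(C(C)C)C(C)C)cc(C(C)(C)C=C)c2c1 | intermediate
10 | sodium (5R)-2,2-bis(2-methoxyethoxy)-3-methyl-5-Ar-2,5-dihydro-1,2-oxaluminol-2-uide (cyclic alkenylaluminate) | CC1=C[C@H](c2ccc3n([Si](C(C)C)(C(C)C)C(C)C)cc(C(C)(C)C=C)c3c2)O[Al-]1(OCCOC)OCCOC.[Na+] | intermediate
11 | (1R,2Z)-3-iodo-1-Ar-but-2-en-1-ol | C/C(I)=C/[C@@H](O)c1ccc2n([Si](C(C)C)(C(C)C)C(C)C)cc(C(C)(C)C=C)c2c1 | intermediate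
12 | 2-methyl-2-vinyl-1,3-dioxolane | C=CC1(C)OCCO1 | starting material
13 | 9-[2-(2-methyl-1,3-dioxolan-2-yl)ethyl]-9-borabicyclo[3.3.1]nonane | CC1(CCB2C3CCCC2CCC3)OCCO1 | intermediate
14 | (1R,2Z)-3-methyl-5-(2-methyl-1,3-dioxolan-2-yl)-1-Ar-pent-2-en-1-ol | C/C(CCC3(C)OCCO3)=C/[C@@H](O)c1ccc2n([Si](C(C)C)(C(C)C)C(C)C)cc(C(C)(C)C=C)c2c1 | intermediate
15 | ethyl bromoacetate | CCOC(=O)CBr | starting material
16 | (2-ethoxy-2-oxoethyl)zinc bromide | CCOC(=O)C[Zn]Br | intermediate
17 | ethyl 2-Ar-acetate | CCOC(=O)Cc1ccc2n([Si](C(C)C)(C(C)C)C(C)C)cc(C(C)(C)C=C)c2c1 | intermediate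
18 | 2-Ar-acetic acid | OC(=O)Cc1ccc2n([Si](C(C)C)(C(C)C)C(C)C)cc(C(C)(C)C=C)c2c1 | intermediate
19 | (1R,2Z)-3-methyl-5-(2-methyl-1,3-dioxolan-2-yl)-1-Ar-pent-2-en-1-yl 2-Ar-acetate | C/C(CCC5(C)OCCO5)=C/[C@@H](OC(=O)Cc1ccc2n([Si](C(C)C)(C(C)C)C(C)C)cc(C(C)(C)C=C)c2c1)c3ccc4n([Si](C(C)C)(C(C)C)C(C)C)cc(C(C)(C)C=C)c4c3 | intermediate
20 | (Z)-O-trimethylsilyl ketene acetal of 19 (aryl cis to OSiMe3) | C/C(CCC5(C)OCCO5)=C/[C@@H](O/C(O[Si](C)(C)C)=C/c1ccc2n([Si](C(C)C)(C(C)C)C(C)C)cc(C(C)(C)C=C)c2c1)c3ccc4n([Si](C(C)C)(C(C)C)C(C)C)cc(C(C)(C)C=C)c4c3 | intermediate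
21 | trimethylsilyl (2R,3S,4E)-3-methyl-3-[2-(2-methyl-1,3-dioxolan-2-yl)ethyl]-2,5-di-Ar-pent-4-enoate | C=CC(C)(C)c1cn([Si](C(C)C)(C(C)C)C(C)C)c2ccc(/C=C/[C@](C)(CCC5(C)OCCO5)[C@@H](C(=O)O[Si](C)(C)C)c3ccc4n([Si](C(C)C)(C(C)C)C(C)C)cc(C(C)(C)C=C)c4c3)cc12 | intermediate
22 | (2R,3S,4E)-3-methyl-3-[2-(2-methyl-1,3-dioxolan-2-yl)ethyl]-2,5-di-Ar-pent-4-enoic acid | C=CC(C)(C)c1cn([Si](C(C)C)(C(C)C)C(C)C)c2ccc(/C=C/[C@](C)(CCC5(C)OCCO5)[C@@H](C(=O)O)c3ccc4n([Si](C(C)C)(C(C)C)C(C)C)cc(C(C)(C)C=C)c4c3)cc12 | intermediate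
23 | (2R,3S,4E)-3-methyl-3-[2-(2-methyl-1,3-dioxolan-2-yl)ethyl]-2,5-di-Ar-pent-4-en-1-ol | C=CC(C)(C)c1cn([Si](C(C)C)(C(C)C)C(C)C)c2ccc(/C=C/[C@](C)(CCC5(C)OCCO5)[C@@H](CO)c3ccc4n([Si](C(C)C)(C(C)C)C(C)C)cc(C(C)(C)C=C)c4c3)cc12 | intermediate
24 | (5S,6R)-7-hydroxy-5-methyl-6-Ar-5-[(E)-2-Ar-ethenyl]heptan-2-one | C=CC(C)(C)c1cn([Si](C(C)C)(C(C)C)C(C)C)c2ccc(/C=C/[C@](C)(CCC(C)=O)[C@@H](CO)c3ccc4n([Si](C(C)C)(C(C)C)C(C)C)cc(C(C)(C)C=C)c4c3)cc12 | intermediate
25 | (2R,3S)-3-methyl-6-oxo-2-Ar-3-[(E)-2-Ar-ethenyl]heptanal | C=CC(C)(C)c1cn([Si](C(C)C)(C(C)C)C(C)C)c2ccc(/C=C/[C@](C)(CCC(C)=O)[C@@H](C=O)c3ccc4n([Si](C(C)C)(C(C)C)C(C)C)cc(C(C)(C)C=C)c4c3)cc12 | intermediate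
26 | (1R,6S)-3,6-dimethyl-1-Ar-6-[(E)-2-Ar-ethenyl]cyclohex-2-ene (1,1'-bis(triisopropylsilyl) derivative of 27) | C=CC(C)(C)c1cn([Si](C(C)C)(C(C)C)C(C)C)c2ccc(/C=C/[C@]3(C)CCC(C)=C[C@H]3c3ccc4n([Si](C(C)C)(C(C)C)C(C)C)cc(C(C)(C)C=C)c4c3)cc12 | intermediate
27 | 5-[(1R,6S)-3,6-dimethyl-6-{(E)-2-[3-(2-methylbut-3-en-2-yl)-1H-indol-5-yl]ethenyl}cyclohex-2-en-1-yl]-3-(2-methylbut-3-en-2-yl)-1H-indole | C=CC(C)(C)c1c[nH]c2ccc(/C=C/[C@]3(C)CCC(C)=C[C@H]3c3ccc4[nH]cc(C(C)(C)C=C)c4c3)cc12 | target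

Total step count: 14.
Longest linear sequence: 12 steps (steps 1–6 and 9–14; steps 7 and 8 form the side branch from 4).

**Steps most likely to fail**

Step 13. The α-aryl aldehyde carbon may enolise on the Lewis-acidic titanium and zinc chlorides before C–C coupling (loss of configuration at ring C1), the two carbonyls may undergo an intramolecular aldol reaction, or the reaction may stop at the pinacolate. The fallback avoids the aldehyde and sets out from hydroxy ketone 24. Appel iodination (I2, PPh3, imidazole, CH2Cl2) would give (5S,6R)-7-iodo-5-methyl-6-Ar-5-[(E)-2-Ar-ethenyl]heptan-2-one F1. Heating with PPh3 in MeCN would give [(2R,3S)-3-methyl-6-oxo-2-Ar-3-[(E)-2-Ar-ethenyl]heptyl]triphenylphosphonium iodide F2. KN(SiMe3)2 in THF–toluene would then form the ylide, which closes the same C2=C3 bond by intramolecular Wittig olefination of the methyl ketone. The fallback returns to the route at 26.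

Step 10. The doubly activated benzylic, allylic ester may ionise or undergo 1,3-transposition before rearrangement, or incomplete control of the ketene acetal geometry may erode the configuration at the benzylic centre. The fallback sets out from allylic alcohol 14 and aldehyde 6 and replaces the ester by an allyl vinyl ether whose E enol ether geometry comes from an (E)-alkenylboronate, so that no enolisation is involved. A boron–Wittig reaction of 6 (CH2(Bpin)2, lithium 2,2,6,6-tetramethylpiperidide, THF, –78 °C) would give (E)-4,4,5,5-tetramethyl-2-(2-Ar-ethenyl)-1,3,2-dioxaborolane F3. Cu(OAc)2-promoted O-alkenylation of 14 with F3 (Et3N, rt) would give (E)-2-Ar-ethenyl (1R,2Z)-3-methyl-5-(2-methyl-1,3-dioxolan-2-yl)-1-Ar-pent-2-en-1-yl ether F4. Its thermal Claisen rearrangement (toluene, 90 °C; same chair, aryl of the E-enol ether equatorial) should give (2R,3S,4E)-3-methyl-3-[2-(2-methyl-1,3-dioxolan-2-yl)ethyl]-2,5-di-Ar-pent-4-enal F5. Ketal hydrolysis (PPTS, acetone–H2O) returns to the route at 25.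

Step 4. The electron-rich aryl aldehyde and a small gaseous alkyne may give low conversion or poor facial discrimination. The fallback sets out from 6 and moves the stereocontrol to a reagent-controlled ketone reduction. Addition of 1-propynylmagnesium bromide (THF, 0 °C) would give racemic 1-Ar-but-2-yn-1-ol F6. MnO2 (CH2Cl2) would give 1-Ar-but-2-yn-1-one F7. Reduction with (S)-2-methyl-CBS-oxazaborolidine and BH3·SMe2 (THF, –30 °C; aryl as the large group, alkynyl as the small group) should give the (S)-alcohol. The fallback returns to the route at 9.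

**Further compounds**
F1 | step 13 | (5S,6R)-7-iodo-5-methyl-6-Ar-5-[(E)-2-Ar-ethenyl]heptan-2-one | C=CC(C)(C)c1cn([Si](C(C)C)(C(C)C)C(C)C)c2ccc(/C=C/[C@](C)(CCC(C)=O)[C@@H](CI)c3ccc4n([Si](C(C)C)(C(C)C)C(C)C)cc(C(C)(C)C=C)c4c3)cc12
F2 | step 13 | [(2R,3S)-3-methyl-6-oxo-2-Ar-3-[(E)-2-Ar-ethenyl]heptyl]triphenylphosphonium iodide | C=CC(C)(C)c1cn([Si](C(C)C)(C(C)C)C(C)C)c2ccc(/C=C/[C@](C)(CCC(C)=O)[C@@H](C[P+](c5ccccc5)(c5ccccc5)c5ccccc5)c3ccc4n([Si](C(C)C)(C(C)C)C(C)C)cc(C(C)(C)C=C)c4c3)cc12.[I-]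
F3 | step 10 | (E)-4,4,5,5-tetramethyl-2-(2-Ar-ethenyl)-1,3,2-dioxaborolane | CC1(C)OB(/C=C/c2ccc3n([Si](C(C)C)(C(C)C)C(C)C)cc(C(C)(C)C=C)c3c2)OC1(C)C
F4 | step 10 | (E)-2-Ar-ethenyl (1R,2Z)-3-methyl-5-(2-methyl-1,3-dioxolan-2-yl)-1-Ar-pent-2-en-1-yl ether | C/C(CCC5(C)OCCO5)=C/[C@@H](O/C=C/c1ccc2n([Si](C(C)C)(C(C)C)C(C)C)cc(C(C)(C)C=C)c2c1)c3ccc4n([Si](C(C)C)(C(C)C)C(C)C)cc(C(C)(C)C=C)c4c3
F5 | step 10 | (2R,3S,4E)-3-methyl-3-[2-(2-methyl-1,3-dioxolan-2-yl)ethyl]-2,5-di-Ar-pent-4-enal | C=CC(C)(C)c1cn([Si](C(C)C)(C(C)C)C(C)C)c2ccc(/C=C/[C@](C)(CCC5(C)OCCO5)[C@@H](C=O)c3ccc4n([Si](C(C)C)(C(C)C)C(C)C)cc(C(C)(C)C=C)c4c3)cc12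
F6 | step 4 | racemic 1-Ar-but-2-yn-1-ol | CC#CC(O)c1ccc2n([Si](C(C)C)(C(C)C)C(C)C)cc(C(C)(C)C=C)c2c1
F7 | step 4 | 1-Ar-but-2-yn-1-one | CC#CC(=O)c1ccc2n([Si](C(C)C)(C(C)C)C(C)C)cc(C(C)(C)C=C)c2c1
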